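All runs are simulated for an exercise, and the scatter is random.

Starting material cannot turn into more target than was lost of it, yet in the eta run, between 1.00 h and 4.00 h, target rose 12 percentage points while starting material fell 7.9 points, more gained than lost.

| flask | starting material | coupling partner | remark | time |
|---|---|---|---|---|
| zeta | 43 mM | 51.6 mM | run made earlier |  |
| gamma | 43 mM | 72 mM | run made earlier |  |
| eta | 43 mM | 110 mM | run made earlier |  |
| alpha | 22 mM | 51.6 mM | run made earlier |  |
| teal | 43 mM | 51.6 mM (fed, over 2.40 h) | a stirred flask in which coupling partner is dosed at a steady rate over 2.40 h without added volume, worked up at 3.0 h | 3.0 h |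
| blue | 43 mM | 51.6 mM | everything together in a closed stirred flask, run for 3.0 h | 3.0 h |
| amber | 43 mM | 51.6 mM | a single well-mixed tank run continuously and read at steady state, 30.0 h in it on average |  |
| grey | 43 mM | 51.6 mM | a single well-mixed tank run continuously and read at steady state, 3.0 h in it on average |  |

| run | time / h | target / % | starting material / % |
|---|---|---|---|
| zeta | 0.667 | 8.0 | 26.8 |
| zeta | 1.33 | 17.2 | 16.8 |
| zeta | 2.00 | 22.7 | 12.2 |
| zeta | 2.50 | 22.4 | 9.5 |
| zeta | 3.00 | 27.6 | 11.5 |
| gamma | 0.333 | 7.0 | 39.6 |
| gamma | 0.833 | 14.9 | 21.0 |
| gamma | 1.50 | 23.0 | 11.6 |
| gamma | 2.50 | 28.6 | 6.6 |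
| gamma | 4.00 | 30.8 | 5.7 |
| eta | 0.250 | 5.0 | 43.0 |
| eta | 0.500 | 12.4 | 23.9 |
| eta | 1.00 | 21.7 | 10.8 |
| eta | 2.00 | 29.4 | 4.0 |
| eta | 4.00 | 33.7 | 2.9 |
| alpha | 0.333 | 2.6 | 44.3 |
| alpha | 0.833 | 12.6 | 22.9 |
| alpha | 1.50 | 19.9 | 14.5 |
| alpha | 2.50 | 24.2 | 8.7 |
| alpha | 4.00 | 32.2 | 6.4 |

(scatter of a reading: 1 percentage point)

- the stated concentrations are those of everything mixed, before any reaction; amounts are the same in each set-up
- on the list of suspects stand: starting material <-> tautomer; starting material + coupling partner -> isomer of the product; coupling partner + tautomer -> target; starting material <-> dormant form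
- the feed brings no volume worth counting
- the earlier runs were made in a closed, stirred flask

1. the set-up with the highest amount of target at the outlet or at the end, in percent of the starting material put in ("none" if the first two lie within 2 percentage points) (teal / blue / amber / grey / none)
2. amount of target at the outlet or at the end, in percent of the starting material put in, teal
3. amount of target at the outlet or at the end, in percent of the starting material put in, blue
4. amount of target at the outlet or at the end, in percent of the starting material put in, amber
5. amount of target at the outlet or at the end, in percent of the starting material put in, grey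

*What do you read from that?* That starting material, the limiting reagent in the eta charge (43 mM against 110 mM of coupling partner), has partly gone somewhere that still feeds target. So the useful figure is the late gain: points of target won per point of starting material lost late in a run.

*Its value?* In the gamma run, from 1.50 h to 4.00 h, the late gain is 1.32.

*That is a ratio of two small differences, each reading scattered by 1 point. Is it really above one?* Gamma alone is weak, but eta gives 1.52, and I take the lower figure.

*Then your number for amber?* At the early end stands the zeta reading at 3.00 h: target 27.6%, starting material 11.5%. At the late end, I count that whole remainder as lost at the late gain, so I say 42.8%.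

*But amber is a tank, not a closed flask.* Yes. Its average time is ten times the zeta span, but its outlet mixes young liquid with old, so I hold this as the high side.

The forecast differs. It names amber best, with teal 24%, blue 26%, grey 20% and amber 33% (range 26% to 44%), on the ground “30 h gives about 85–90% conversion at roughly the same selectivity”.

Amber gives 40.3%, 7.3 points above the forecast and the highest; blue gives 26.2%, teal 22.0% and grey 20.7%.

    starting material ⇌ tautomer (K = 0.906, k = 0.0327 min⁻¹)
    starting material + coupling partner → isomer of the product (k = 0.196 M⁻¹ min⁻¹)
    coupling partner + tautomer → target (k = 0.264 M⁻¹ min⁻¹)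
    starting material ⇌ dormant form (K = 2.07, k = 0.0121 min⁻¹)

With the backward step from dormant form to starting material struck out, amber gives 23.8%. Amber's 40.3% lies 2.5 points below the 42.8% reckoned from the zeta reading. Grey's outlet has [starting material] of 8.83 mM, 20.5% of the charge; counted as lost at the late gain on top of grey's 20.7%, that stock gives 47.8%, more than amber's 40.3%.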